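## Retrosynthetic overview

1. Target ⇒ double C‑prenylation (the second one dearomatising) at the one free ring carbon of an aromatic acylphloroglucinol that already carries the hydroxylated p‑menthenyl unit.
2. Tertiary C–OH ⇒ key step: trans‑diaxial Markovnikov hydration of a 2‑aryl‑1‑methylcyclohexene, with bromine as a traceless auxiliary, so that OH ends cis to aryl and isopropenyl.
3. Aryl–C bond ⇒ aromatic Claisen rearrangement of an aryl cis‑carvyl ether (1,3‑chirality transfer); ether ⇒ Mitsunobu coupling (inversion) of phlorisobutyrophenone with trans‑carveol.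
4. trans‑Carveol ⇒ (R)‑carvone (Luche reduction, Mitsunobu inversion); phlorisobutyrophenone ⇒ phloroglucinol + isobutyryl chloride.
5. Rings: none is built. The cyclohexane comes intact from carvone; the trione ring is the phloroglucinol ring, dearomatised in the last step.

Assumption: the target is drawn as one enol tautomer of its β‑triketone core and all tautomers are treated as the same compound; natural (R)‑(−)‑carvone is the source of absolute configuration.

## Route

Step 1
Reactants: 1 phloroglucinol (benzene-1,3,5-triol); 2 isobutyryl chloride (2-methylpropanoyl chloride)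
Product: 3 phlorisobutyrophenone [2-methyl-1-(2,4,6-trihydroxyphenyl)propan-1-one]
Conditions: AlCl3 (3.5 equiv), PhNO2, 65 °C
Reagents that add atoms: none
Why: Friedel–Crafts acylation of the symmetric, very nucleophilic triol gives one C‑acyl product, and the new ketone deactivates the ring against a second acylation; no stereocentre is involved.

Step 2
Reactants: 4 (R)-(−)-carvone [(5R)-2-methyl-5-(prop-1-en-2-yl)cyclohex-2-en-1-one]
Product: 5 (−)-cis-carveol [(1R,5R)-2-methyl-5-(prop-1-en-2-yl)cyclohex-2-en-1-ol]
Conditions: NaBH4, CeCl3·7H2O, MeOH, 0 °C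
Reagents that add atoms: none
Why: Luche 1,2‑reduction; axial hydride delivery to the enone gives the pseudo‑equatorial alcohol cis to isopropenyl with high diastereoselectivity, and C5 is untouched.

Step 3
Reactants: 5 (−)-cis-carveol
Product: 7 (−)-trans-carveol [(1S,5R)-2-methyl-5-(prop-1-en-2-yl)cyclohex-2-en-1-ol], via trans-carvyl 4-nitrobenzoate 6 (not isolated)
Conditions: 4-O2NC6H4CO2H, PPh3, DIAD, THF, 0 °C to rt; then K2CO3, MeOH, rt
Reagents that add atoms: 4-nitrobenzoic acid, OC(=O)c1ccc(cc1)[N+](=O)[O-]
Why: Mitsunobu esterification inverts the carbinol carbon by SN2 displacement of the oxyphosphonium group, and methanolysis cleaves the acyl–oxygen bond, so the inverted configuration (OH trans to isopropenyl) is kept.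

Step 4
Reactants: 3 phlorisobutyrophenone; 7 (−)-trans-carveol
Product: 8 1-(2,6-dihydroxy-4-{[(1R,5R)-2-methyl-5-(prop-1-en-2-yl)cyclohex-2-en-1-yl]oxy}phenyl)-2-methylpropan-1-one
Conditions: PPh3, DIAD, THF, 0 °C to rt (3 in 1.5-fold excess)
Reagents that add atoms: none
Why: Mitsunobu etherification; the para hydroxyl (the most acidic one, not hydrogen‑bonded to the ketone) is alkylated with SN2 inversion, so the ether oxygen ends cis to isopropenyl, as the next step requires.

Step 5
Reactants: 8 aryl cis-carvyl ether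
Product: 11 2-[(1S,5S)-2-methyl-5-(prop-1-en-2-yl)cyclohex-2-en-1-yl]-4-(2-methylpropanoyl)benzene-1,3,5-triyl triacetate, via ether diacetate 9 (not isolated), via rearranged phenol diacetate 10 (not isolated)
Conditions: Ac2O, NaOAc, PhNEt2, 190 °C, sealed tube
Reagents that add atoms: acetic anhydride, CC(=O)OC(C)=O
Why: acetylative aromatic Claisen rearrangement; the suprafacial [3,3] shift bonds the (equivalent) ortho carbon to the alkene terminus on the face that carried oxygen, which sets the aryl‑bearing stereocentre cis to isopropenyl, and in‑situ acetylation stops the flanking phenols from adding to the new ring alkene.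

Step 6
Reactants: 11 cyclohexenyl triacetate
Product: 13 2-[(1R,2R,5S)-2-hydroxy-2-methyl-5-(prop-1-en-2-yl)cyclohexyl]-4-(2-methylpropanoyl)benzene-1,3,5-triyl triacetate, via bromohydrin 12 (not isolated)
Conditions: NBS (1.05 equiv), acetone/H2O 4:1, 0 °C, dark; then Bu3SnH (1.5 equiv), Et3B (0.2 equiv), air, rt, same flask
Reagents that add atoms: water, O
Why: Proposed new method: a one‑flask bromonium‑relay hydration in which NBS transfers Br+ reversibly to the more electron‑rich trisubstituted ring alkene (the 1,1‑disubstituted isopropenyl group is spared, as in the bromohydrin formation of limonene), water opens only the bromonium ion lying anti to the aryl group at the tertiary carbon through a trans‑diaxial chair transition state (Markovnikov plus Fürst–Plattner control), which sets the C–OH bond axial and therefore cis to the equatorial aryl and isopropenyl groups, and the Bu3Sn radical then abstracts the secondary bromine so that bromine acts as a traceless stereodirecting electrophile while the flanking acetates keep the phenol oxygens from closing a dihydrobenzofuran; the closest known reaction type is the two‑operation sequence of aqueous NBS bromohydrin formation followed by radical hydrodebromination of an isolated halohydrin.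

Step 7
Reactants: 13 hydrated triacetate; 14 prenyl bromide (1-bromo-3-methylbut-2-ene)
Product: 16 3,5-dihydroxy-4-[(1R,2R,5S)-2-hydroxy-2-methyl-5-(prop-1-en-2-yl)cyclohexyl]-6,6-bis(3-methylbut-2-en-1-yl)-2-(2-methylpropanoyl)cyclohexa-2,4-dien-1-one (target CNP0324849.1), via deacetylated triol 15 (not isolated)
Conditions: KOH, MeOH/H2O, 0 °C to rt; then 14 (2.3 equiv), 0 °C; NaH2PO4 buffer work-up
Reagents that add atoms: none
Why: saponification frees the phenoxide, whose only unsubstituted ring carbon is C‑alkylated twice (the second alkylation dearomatising, as in lupulone‑type syntheses) to give the gem‑diprenyl β‑triketone enolate; the tertiary alcohol and all three stereocentres are untouched.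

## Compound list

1 | phloroglucinol (benzene-1,3,5-triol) | Oc1cc(O)cc(O)c1 | starting material
2 | isobutyryl chloride | CC(C)C(Cl)=O | starting material
3 | phlorisobutyrophenone, 2-methyl-1-(2,4,6-trihydroxyphenyl)propan-1-one | CC(C)C(=O)c1c(O)cc(O)cc1O | intermediate
4 | (R)-(−)-carvone, (5R)-2-methyl-5-(prop-1-en-2-yl)cyclohex-2-en-1-one | CC1=CC[C@H](CC1=O)C(C)=C | starting material
5 | (−)-cis-carveol, (1R,5R)-2-methyl-5-(prop-1-en-2-yl)cyclohex-2-en-1-ol (OH cis to isopropenyl) | CC1=CC[C@H](C[C@H]1O)C(C)=C | intermediate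
6 | (1S,5R)-2-methyl-5-(prop-1-en-2-yl)cyclohex-2-en-1-yl 4-nitrobenzoate (trans; not isolated) | CC1=CC[C@H](C[C@@H]1OC(=O)c1ccc(cc1)[N+](=O)[O-])C(C)=C | intermediate
7 | (−)-trans-carveol, (1S,5R)-2-methyl-5-(prop-1-en-2-yl)cyclohex-2-en-1-ol (OH trans to isopropenyl) | CC1=CC[C@H](C[C@@H]1O)C(C)=C | intermediate
8 | 1-(2,6-dihydroxy-4-{[(1R,5R)-2-methyl-5-(prop-1-en-2-yl)cyclohex-2-en-1-yl]oxy}phenyl)-2-methylpropan-1-one (ether O cis to isopropenyl) | CC1=CC[C@H](C[C@H]1Oc1cc(O)c(C(=O)C(C)C)c(O)c1)C(C)=C | intermediate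
9 | 5-{[(1R,5R)-2-methyl-5-(prop-1-en-2-yl)cyclohex-2-en-1-yl]oxy}-2-(2-methylpropanoyl)benzene-1,3-diyl diacetate (not isolated) | CC1=CC[C@H](C[C@H]1Oc1cc(OC(C)=O)c(C(=O)C(C)C)c(OC(C)=O)c1)C(C)=C | intermediate
10 | 5-hydroxy-4-[(1S,5S)-2-methyl-5-(prop-1-en-2-yl)cyclohex-2-en-1-yl]-2-(2-methylpropanoyl)benzene-1,3-diyl diacetate (not isolated) | C=C(C)[C@H]1CC=C(C)[C@@H](c2c(O)cc(OC(C)=O)c(C(=O)C(C)C)c2OC(C)=O)C1 | intermediate
11 | 2-[(1S,5S)-2-methyl-5-(prop-1-en-2-yl)cyclohex-2-en-1-yl]-4-(2-methylpropanoyl)benzene-1,3,5-triyl triacetate (aryl cis to isopropenyl) | C=C(C)[C@H]1CC=C(C)[C@@H](c2c(OC(C)=O)cc(OC(C)=O)c(C(=O)C(C)C)c2OC(C)=O)C1 | intermediate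
12 | 2-[(1R,2S,3S,5R)-3-bromo-2-hydroxy-2-methyl-5-(prop-1-en-2-yl)cyclohexyl]-4-(2-methylpropanoyl)benzene-1,3,5-triyl triacetate (OH cis to aryl and isopropenyl, Br trans to OH; not isolated) | C=C(C)[C@H]1C[C@H](Br)[C@@](C)(O)[C@@H](c2c(OC(C)=O)cc(OC(C)=O)c(C(=O)C(C)C)c2OC(C)=O)C1 | intermediate
13 | 2-[(1R,2R,5S)-2-hydroxy-2-methyl-5-(prop-1-en-2-yl)cyclohexyl]-4-(2-methylpropanoyl)benzene-1,3,5-triyl triacetate | C=C(C)[C@H]1CC[C@@](C)(O)[C@@H](c2c(OC(C)=O)cc(OC(C)=O)c(C(=O)C(C)C)c2OC(C)=O)C1 | intermediate
14 | prenyl bromide, 1-bromo-3-methylbut-2-ene | CC(C)=CCBr | starting material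
15 | 2-methyl-1-{2,4,6-trihydroxy-3-[(1R,2R,5S)-2-hydroxy-2-methyl-5-(prop-1-en-2-yl)cyclohexyl]phenyl}propan-1-one (not isolated) | C=C(C)[C@H]1CC[C@@](C)(O)[C@@H](c2c(O)cc(O)c(C(=O)C(C)C)c2O)C1 | intermediate
16 | 3,5-dihydroxy-4-[(1R,2R,5S)-2-hydroxy-2-methyl-5-(prop-1-en-2-yl)cyclohexyl]-6,6-bis(3-methylbut-2-en-1-yl)-2-(2-methylpropanoyl)cyclohexa-2,4-dien-1-one | C=C(C)[C@H]1CC[C@@](C)(O)[C@@H](C2=C(O)C(CC=C(C)C)(CC=C(C)C)C(=O)C(C(=O)C(C)C)=C2O)C1 | target

## Step count and risks

Total step count: 7. Longest linear sequence: 6 (steps 2 to 7, from (R)‑carvone).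

The three steps most likely to fail:

**Step 5 (acetylative Claisen).** At 190 °C the ether may lose the terpene by elimination, or rearrange slowly once the ring is acetylated. The fallback makes the aryl–carbon bond intermolecularly; it sets out from 3 and 5 and comes back at 11. Alcohol 5 is converted into (1R,5R)-2-methyl-5-(prop-1-en-2-yl)cyclohex-2-en-1-yl methyl carbonate F1 (ClCO2Me, pyridine). F1 is coupled with 3 by zerovalent‑palladium allylic alkylation at carbon (Pd2(dba)3, DACH‑phenyl Trost ligand, CH2Cl2). The ring carbon attacks the Cs‑symmetric π‑allyl anti to palladium, so the aryl group enters cis to isopropenyl. Because the π‑allyl is symmetric, the ligand enantiomer must be chosen so that attack occurs at the terminus remote from the departed carbonate; the other terminus gives the enantiomer. This yields 2-methyl-1-{2,4,6-trihydroxy-3-[(1S,5S)-2-methyl-5-(prop-1-en-2-yl)cyclohex-2-en-1-yl]phenyl}propan-1-one F2, and peracetylation (Ac2O, pyridine, DMAP) gives 11.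

**Step 6 (proposed new one‑flask hydration).** The ring alkene is shielded by the diacetoxyaryl group, so bromohydrin formation at the isopropenyl group may compete, and the in‑flask radical reduction may be disturbed by the aqueous medium. The fallback uses only known reactions; it sets out from 11 and comes back at 15. Bromohydrin 12 is made with NBS in aqueous acetone and isolated. K2CO3 in MeOH then closes the oxirane and removes the acetates, giving 2-methyl-1-{2,4,6-trihydroxy-3-[1-methyl-4-(prop-1-en-2-yl)-7-oxabicyclo[4.1.0]heptan-2-yl]phenyl}propan-1-one F3 (oxirane oxygen, aryl and isopropenyl all on the same ring face). LiEt3BH in THF opens the oxirane at its secondary carbon to give triol 15, which is carried into the alkylation stage of step 7.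

**Step 7 (double prenylation).** O‑prenylation, mono‑alkylation and hydrolysis of the bromide can lower the yield, and the product cyclises with acid. The fallback changes the alkylation mechanism; it sets out from 13 and comes back at 16. Methanolysis (K2CO3, MeOH) gives isolated 15, which is prenylated under neutral conditions with Pd(PPh3)4 and prenyl methyl carbonate (2.2 equiv) in THF, through a π‑prenyl palladium electrophile.

## Further compounds

F1 | step 5 | (1R,5R)-2-methyl-5-(prop-1-en-2-yl)cyclohex-2-en-1-yl methyl carbonate | CC1=CC[C@H](C[C@H]1OC(=O)OC)C(C)=C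
F2 | step 5 | 2-methyl-1-{2,4,6-trihydroxy-3-[(1S,5S)-2-methyl-5-(prop-1-en-2-yl)cyclohex-2-en-1-yl]phenyl}propan-1-one | C=C(C)[C@H]1CC=C(C)[C@@H](c2c(O)cc(O)c(C(=O)C(C)C)c2O)C1
F3 | step 6 | 2-methyl-1-{2,4,6-trihydroxy-3-[1-methyl-4-(prop-1-en-2-yl)-7-oxabicyclo[4.1.0]heptan-2-yl]phenyl}propan-1-one, oxirane oxygen cis to aryl and isopropenyl | C=C(C)[C@H]1C[C@H]2O[C@@]2(C)[C@@H](c3c(O)cc(O)c(C(=O)C(C)C)c3O)C1
F0 | step 7 | none | none
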